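**Retrosynthetic overview**
1. Target 8 ⇐ epoxy alcohol 7: chloride opens the vinyl oxirane at allylic C2, anti to the ring oxygen (sets C2–Cl, frees C1–OH).
2. 7 ⇐ cis-1,4-diol 6: cyclodehydration of the C1/C2 trans-diol with inversion at C2; 6 ⇐ endoperoxide 5 by O–O reduction.
3. Key step, 5 ⇐ diene 4: [4+2] of singlet oxygen anti to the C1/C6 oxygens; the two peroxide-containing six-membered rings of a 2,3-dioxabicyclo[2.2.2]octene close in one operation and set C2 and C5.
4. 4 ⇐ triol 3 ⇐ diol acid 2 ⇐ sodium benzoate 1: dibenzoylation, acid reduction, enzymatic ipso,ortho-cis-dihydroxylation (sets C1 and C6).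
5. Ring order: carbocycle (dearomatised benzoate) → bicyclic peroxide (step 4, opened in step 5) → oxirane (step 6, opened in step 7).

Assumption: the whole-cell biocatalyst Ralstonia eutropha B9 (benzoate 1,2-dioxygenase active, cis-diol dehydrogenase blocked) is treated as a reagent, so the route starts from sodium benzoate.
Locants used in all names: C1 = quaternary carbinol carbon carrying the CH2O carbon; C2 = the carbon that ends as CHCl; C3=C4; C5 = CHOH; C6 = CHOBz.

**Step 1**
Reactants: 1 sodium benzoate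
Product: 2 (1S,6R)-1,6-dihydroxycyclohexa-2,4-diene-1-carboxylic acid
Conditions: R. eutropha B9 whole cells, fructose/mineral salts medium, air, 30 °C, pH 7, fed-batch; then HCl to pH 3, EtOAc extraction
Reagents that add atoms: dioxygen, O=O
Why: Enzymatic dearomatising cis-dihydroxylation (microbial arene oxidation): benzoate 1,2-dioxygenase adds both oxygen atoms of O2 to the ipso/ortho bond from one face, and the blocked dehydrogenase lets the enantiopure (1S,6R) cis-diol accumulate, which fixes C1 and C6 of the target.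

**Step 2**
Reactants: 2 (1S,6R)-1,6-dihydroxycyclohexa-2,4-diene-1-carboxylic acid
Product: 3 (1R,6R)-1-(hydroxymethyl)cyclohexa-2,4-diene-1,6-diol
Conditions: LiAlH4 (4 equiv), THF, 0 → 45 °C; Fieser work-up
Reagents that add atoms: none
Why: Hydride reduction of a carboxylic acid to the primary alcohol with LiAlH4 proceeds under non-acidic conditions that leave the diene and both carbinol centres untouched, C1 changing only its descriptor (S to R) because CH2OH now ranks below C6.

**Step 3**
Reactants: 3 (1R,6R)-1-(hydroxymethyl)cyclohexa-2,4-diene-1,6-diol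
Product: 4 [(1R,6R)-6-(benzoyloxy)-1-hydroxycyclohexa-2,4-dien-1-yl]methyl benzoate
Conditions: BzCl (2.2 equiv), pyridine, CH2Cl2, −10 → 0 °C; used promptly
Reagents that add atoms: benzoyl chloride, O=C(Cl)c1ccccc1
Why: Acyl chloride/pyridine esterification takes the primary and the secondary hydroxyl while the hindered tertiary C1–OH stays free, and no stereocentre is touched.

**Step 4 (key step)**
Reactants: 4 [(1R,6R)-6-(benzoyloxy)-1-hydroxycyclohexa-2,4-dien-1-yl]methyl benzoate
Product: 5 [(1R,2R,5S,6R)-6-(benzoyloxy)-1-hydroxy-2,5-epidioxycyclohex-3-en-1-yl]methyl benzoate (a 2,3-dioxabicyclo[2.2.2]oct-5-ene; peroxide bridge on the face opposite the C1–OH and C6–OBz)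
Conditions: O2, rose bengal (cat.), visible light, CH2Cl2–MeOH 4:1, −30 °C
Reagents that add atoms: dioxygen, O=O
Why: Hetero-Diels–Alder [4+2] cycloaddition of singlet oxygen to the s-cis diene, which in a protic medium (no hydroxyl-directed syn delivery) approaches anti to the allylic oxygens at C1 and C6, so both new C–O bonds at C2 and C5 form on the face of the CH2OBz group and both peroxide rings of the bicycle close at once.

**Step 5**
Reactants: 5 [(1R,2R,5S,6R)-6-(benzoyloxy)-1-hydroxy-2,5-epidioxycyclohex-3-en-1-yl]methyl benzoate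
Product: 6 [(1S,2R,5S,6R)-6-(benzoyloxy)-1,2,5-trihydroxycyclohex-3-en-1-yl]methyl benzoate
Conditions: Zn dust, AcOH, CH2Cl2, 0 °C → rt
Reagents that add atoms: none
Why: Dissolving-metal reduction cleaves only the weak O–O bond, so both C–O bonds are kept and the cis-1,4-diol is obtained with C2 and C5 unchanged and the esters and alkene intact.

**Step 6**
Reactants: 6 [(1S,2R,5S,6R)-6-(benzoyloxy)-1,2,5-trihydroxycyclohex-3-en-1-yl]methyl benzoate
Product: 7 [(1S,2S,5S,6R)-6-(benzoyloxy)-1,2-epoxy-5-hydroxycyclohex-3-en-1-yl]methyl benzoate (oxirane on the face of the former C1–OH; pipoxide framework)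
Conditions: PPh3 (1.3 equiv), DIAD (1.3 equiv), THF, 0 °C → rt
Reagents that add atoms: none
Why: Mitsunobu cyclodehydration of the vicinal trans-diol, in which the phosphonium-activated secondary allylic C2–OH is displaced from the rear by the adjacent tertiary C1 oxygen (3-exo-tet SN2), inverting C2, while the isolated C5–OH has no vicinal partner and is recovered.

**Step 7**
Reactants: 7 [(1S,2S,5S,6R)-6-(benzoyloxy)-1,2-epoxy-5-hydroxycyclohex-3-en-1-yl]methyl benzoate
Product: 8 [(1R,2R,5S,6R)-6-(benzoyloxy)-2-chloro-1,5-dihydroxycyclohex-3-en-1-yl]methyl benzoate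
Conditions: HCl (1 M in Et2O, 1.5 equiv), CH2Cl2, −40 → −10 °C; NaHCO3 quench
Reagents that add atoms: hydrogen chloride, Cl
Why: Acid-promoted SN2 ring opening of the vinyl oxirane by chloride at the allylic carbon C2, anti to the oxirane oxygen (trans-diaxial epoxide opening), is a second inversion at C2 that gives the trans chlorohydrin with chlorine cis to the C5 hydroxyl and leaves the tertiary C1–OH.

**Compound list**
1 | sodium benzoate | [Na+].[O-]C(=O)c1ccccc1 | starting material
2 | (1S,6R)-1,6-dihydroxycyclohexa-2,4-diene-1-carboxylic acid | OC(=O)[C@]1(O)C=CC=C[C@H]1O | intermediate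
3 | (1R,6R)-1-(hydroxymethyl)cyclohexa-2,4-diene-1,6-diol | OC[C@]1(O)C=CC=C[C@H]1O | intermediate
4 | [(1R,6R)-6-(benzoyloxy)-1-hydroxycyclohexa-2,4-dien-1-yl]methyl benzoate | O=C(OC[C@]1(O)C=CC=C[C@H]1OC(=O)c1ccccc1)c1ccccc1 | intermediate
5 | [(1R,2R,5S,6R)-6-(benzoyloxy)-1-hydroxy-2,5-epidioxycyclohex-3-en-1-yl]methyl benzoate | O=C(OC[C@]1(O)[C@H]2C=C[C@H](OO2)[C@H]1OC(=O)c1ccccc1)c1ccccc1 | intermediate
6 | [(1S,2R,5S,6R)-6-(benzoyloxy)-1,2,5-trihydroxycyclohex-3-en-1-yl]methyl benzoate | O=C(OC[C@]1(O)[C@H](O)C=C[C@H](O)[C@H]1OC(=O)c1ccccc1)c1ccccc1 | intermediate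
7 | [(1S,2S,5S,6R)-6-(benzoyloxy)-1,2-epoxy-5-hydroxycyclohex-3-en-1-yl]methyl benzoate | O=C(OC[C@]12O[C@H]1C=C[C@H](O)[C@H]2OC(=O)c1ccccc1)c1ccccc1 | intermediate
8 | [(1R,2R,5S,6R)-6-(benzoyloxy)-2-chloro-1,5-dihydroxycyclohex-3-en-1-yl]methyl benzoate | O=C(OC[C@]1(O)[C@H](Cl)C=C[C@H](O)[C@H]1OC(=O)c1ccccc1)c1ccccc1 | target

Total step count: 7. Longest linear sequence: 7 (the route is fully linear).

**Three steps most likely to fail**

Step 6 (cyclodehydration in the presence of the free C5–OH). The C5–OH may itself be activated, with participation of the C6 benzoate, or may attack C4 in an SN2′ sense once C2–O is activated. Fallback: starting from 6, the less hindered allylic C5–OH is silylated (Et3SiCl, imidazole, CH2Cl2, −20 °C; C2–OH sits next to the quaternary centre and reacts more slowly) to give [(1S,2R,5S,6R)-6-(benzoyloxy)-1,2-dihydroxy-5-(triethylsilyloxy)cyclohex-3-en-1-yl]methyl benzoate F4. With only one secondary hydroxyl left, the step 6 conditions close the oxirane to [(1S,2S,5S,6R)-6-(benzoyloxy)-1,2-epoxy-5-(triethylsilyloxy)cyclohex-3-en-1-yl]methyl benzoate F5. HCl in wet THF then opens the oxirane as in step 7 and cleaves the silyl ether in the same flask, so the sequence comes back to the route at 8.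

Step 4 (facial selectivity of the cycloaddition). The free tertiary hydroxyl could steer singlet oxygen to its own face, and the desired face carries the CH2OBz group. Fallback: starting from 4, the tertiary hydroxyl is capped (TMSOTf, 2,6-lutidine, CH2Cl2, −78 °C) to give [(1R,6R)-6-(benzoyloxy)-1-(trimethylsilyloxy)cyclohexa-2,4-dien-1-yl]methyl benzoate F2, so that both oxygens on that face are bulky non-donors. Photooxygenation (O2, TPP, CH2Cl2, −30 °C) then gives [(1R,2R,5S,6R)-6-(benzoyloxy)-2,5-epidioxy-1-(trimethylsilyloxy)cyclohex-3-en-1-yl]methyl benzoate F3 by steric control alone. Zn in AcOH–H2O–THF reduces the peroxide and hydrolyses the tertiary silyl ether, coming back to the route at 6.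

Step 2 (LiAlH4 on the unprotected dihydroxy acid). Risks are an insoluble aluminium carboxylate, incomplete reduction and loss of the water-soluble triol on work-up. Fallback: starting from 2, the acid is esterified (TMSCHN2, MeOH–toluene, 0 °C) to methyl (1S,6R)-1,6-dihydroxycyclohexa-2,4-diene-1-carboxylate F1. This α-hydroxy ester is reduced under mild conditions (NaBH4, EtOH, 0 °C), coming back to the route at 3.

**Further compounds**
F1 | step 2 | methyl (1S,6R)-1,6-dihydroxycyclohexa-2,4-diene-1-carboxylate | COC(=O)[C@]1(O)C=CC=C[C@H]1O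
F2 | step 4 | [(1R,6R)-6-(benzoyloxy)-1-(trimethylsilyloxy)cyclohexa-2,4-dien-1-yl]methyl benzoate | O=C(OC[C@]1(O[Si](C)(C)C)C=CC=C[C@H]1OC(=O)c1ccccc1)c1ccccc1
F3 | step 4 | [(1R,2R,5S,6R)-6-(benzoyloxy)-2,5-epidioxy-1-(trimethylsilyloxy)cyclohex-3-en-1-yl]methyl benzoate | O=C(OC[C@]1(O[Si](C)(C)C)[C@H]2C=C[C@H](OO2)[C@H]1OC(=O)c1ccccc1)c1ccccc1
F4 | step 6 | [(1S,2R,5S,6R)-6-(benzoyloxy)-1,2-dihydroxy-5-(triethylsilyloxy)cyclohex-3-en-1-yl]methyl benzoate | O=C(OC[C@]1(O)[C@H](O)C=C[C@H](O[Si](CC)(CC)CC)[C@H]1OC(=O)c1ccccc1)c1ccccc1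
F5 | step 6 | [(1S,2S,5S,6R)-6-(benzoyloxy)-1,2-epoxy-5-(triethylsilyloxy)cyclohex-3-en-1-yl]methyl benzoate | O=C(OC[C@]12O[C@H]1C=C[C@H](O[Si](CC)(CC)CC)[C@H]2OC(=O)c1ccccc1)c1ccccc1
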